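**Plan**

Numbering: ring A (cyclopentane) is C1 (CH2), C2 (isopropenyl CH), C3 (CH2), C4 (O-bearing CH), C5 (spiro carbon); ring B (cyclohexenone) is C5, C6 (methylated alkene carbon), C7 (alkene CH), C8 (C=O), C9 (acetoxy CH), C10 (methyl CH). Enabling feature: the C4 oxygen stands on the face of ring A that carries C10, and the C10 methyl is cis to C4 across ring B, so oxygen and methyl carbon can be tied through one silicon atom into a six-membered ring.
Retrosynthetic cuts, in order: C9–OAc; C6–CH3; the C4 ester; the C10–CH3 bond, made as C10–CH2Si from the C4 oxygen (key); C5–C1 (ring A, phenoxide para-alkylation); the C4–C5 aryl–carbonyl bond; the C2–isopropenyl bond.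
Forward order: isopropenyl is added to furan-2(5H)-one, the lactone is opened by an aryllithium from 4-bromophenol, ring A closes by dearomatising alkylation to a spirodienone with two identical arms, the siloxane ring closes in the radical step, and ring B is then esterified at C4–O, methylated at C6 and acetoxylated at C9.
Stereochemistry: C2 from a rhodium/(R)-BINAP conjugate addition; C4 from a CBS reduction; C5 and C10 together from the C4-anchored tether; C9 from substrate control (acetate trans to the C10 methyl).

Key step: step 10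

**Route**

Step 1
Reactants: 1 4-bromophenol
Product: 2 tert-butyl(4-bromophenoxy)dimethylsilane
Conditions: TBSCl, imidazole, DMF, rt
Reagents that add atoms: tert-butyldimethylsilyl chloride, CC(C)(C)[Si](C)(C)Cl
Why: Imidazole-promoted O-silylation of a phenol gives an aryl silyl ether that tolerates bromine–lithium exchange and can later be cleaved by fluoride in preference to an alkyl silyl ether.

Step 2
Reactants: 3 furan-2(5H)-one; 4 potassium trifluoro(prop-1-en-2-yl)borate
Product: 5 (R)-4-(prop-1-en-2-yl)dihydrofuran-2(3H)-one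
Conditions: [Rh(cod)2]BF4 (3 mol %), (R)-BINAP (3.3 mol %), toluene/H2O 4:1, 100 °C
Reagents that add atoms: none
Why: Hayashi–Miyaura rhodium-catalysed asymmetric 1,4-addition of an alkenylboron reagent to an α,β-unsaturated lactone, in which the (R)-BINAP-bound alkenylrhodium species should select the butenolide face in the sense known for cyclic enones and lactones and so set C2 as (R) (the antipodal ligand is equally available).

Step 3
Reactants: 2 tert-butyl(4-bromophenoxy)dimethylsilane; 5 (R)-4-(prop-1-en-2-yl)dihydrofuran-2(3H)-one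
Product: 8 (3R)-1-[4-(tert-butyldimethylsilyloxy)phenyl]-3-(hydroxymethyl)-4-methylpent-4-en-1-one, via aryllithium 6 (not isolated), via lithium hemiketalate 7 (not isolated)
Conditions: 2, n-BuLi, THF, −78 °C; cannulated into 5, THF, −78 °C; AcOH, −78 °C to rt
Reagents that add atoms: none
Why: Bromine–lithium exchange followed by acyl substitution on a γ-lactone, where hemiketalate 7 should persist at −78 °C until the cold acetic acid quench so that a single aryl group adds and C2 is untouched.

Step 4
Reactants: 8 (3R)-1-[4-(tert-butyldimethylsilyloxy)phenyl]-3-(hydroxymethyl)-4-methylpent-4-en-1-one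
Product: 9 (3R)-3-(bromomethyl)-1-[4-(tert-butyldimethylsilyloxy)phenyl]-4-methylpent-4-en-1-one
Conditions: CBr4, PPh3, CH2Cl2, 0 °C
Reagents that add atoms: tetrabromomethane, BrC(Br)(Br)Br
Why: Appel bromination under neutral conditions converts the primary alcohol into the electrophile for the later ring closure without enolising the aryl ketone.

Step 5
Reactants: 9 (3R)-3-(bromomethyl)-1-[4-(tert-butyldimethylsilyloxy)phenyl]-4-methylpent-4-en-1-one
Product: 10 (1S,3R)-3-(bromomethyl)-1-[4-(tert-butyldimethylsilyloxy)phenyl]-4-methylpent-4-en-1-ol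
Conditions: (R)-2-methyl-CBS-oxazaborolidine [(R)-1-methyl-3,3-diphenyltetrahydro-1H,3H-pyrrolo[1,2-c][1,3,2]oxazaborole] (20 mol %), catecholborane, toluene, −78 to −40 °C; MeOH, then pH 7 buffer
Reagents that add atoms: none
Why: Corey–Bakshi–Shibata reduction with the aryl group as the large and the CH2 chain as the small substituent should give the (S)-carbinol (C4) from the (R)-catalyst, and catecholborane at low temperature spares the isopropenyl group and the bromide.

Step 6
Reactants: 10 (1S,3R)-3-(bromomethyl)-1-[4-(tert-butyldimethylsilyloxy)phenyl]-4-methylpent-4-en-1-ol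
Product: 11 tert-butyl{[(1S,3R)-3-(bromomethyl)-1-[4-(tert-butyldimethylsilyloxy)phenyl]-4-methylpent-4-en-1-yl]oxy}dimethylsilane
Conditions: TBSOTf, 2,6-lutidine, CH2Cl2, −78 °C
Reagents that add atoms: tert-butyldimethylsilyl trifluoromethanesulfonate, CC(C)(C)[Si](C)(C)OS(=O)(=O)C(F)(F)F
Why: Silyl triflate silylation with a hindered pyridine base is fast at −78 °C and never forms an alkoxide, so the 4-bromo alcohol should not close to a tetrahydrofuran.

Step 7
Reactants: 11 tert-butyl{[(1S,3R)-3-(bromomethyl)-1-[4-(tert-butyldimethylsilyloxy)phenyl]-4-methylpent-4-en-1-yl]oxy}dimethylsilane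
Product: 13 (2R,4S)-4-(tert-butyldimethylsilyloxy)-2-(prop-1-en-2-yl)spiro[4.5]deca-6,9-dien-8-one, via tetrabutylammonium phenoxide 12 (not isolated)
Conditions: Bu4NF (1.05 equiv), THF (0.01 M), 0 to 40 °C
Reagents that add atoms: none
Why: One equivalent of fluoride should cleave only the aryl silyl ether, and phenoxide 12 then alkylates through its para carbon in an Ar1-5 (5-exo-tet) dearomatising cyclisation; dilution suppresses intermolecular O-alkylation, and the two identical dienone arms leave C5 non-stereogenic.

Step 8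
Reactants: 13 (2R,4S)-4-(tert-butyldimethylsilyloxy)-2-(prop-1-en-2-yl)spiro[4.5]deca-6,9-dien-8-one
Product: 14 (2R,4S)-4-hydroxy-2-(prop-1-en-2-yl)spiro[4.5]deca-6,9-dien-8-one
Conditions: HF·pyridine, pyridine, THF, 0 °C to rt
Reagents that add atoms: none
Why: Acidic fluoride desilylation frees the C4 alcohol without ever forming the C4 alkoxide, which could cleave the C4–C5 bond in an aromatising retro-aldol fragmentation.

Step 9
Reactants: 14 (2R,4S)-4-hydroxy-2-(prop-1-en-2-yl)spiro[4.5]deca-6,9-dien-8-one; 15 (bromomethyl)chlorodimethylsilane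
Product: 16 (2R,4S)-4-{[(bromomethyl)dimethylsilyl]oxy}-2-(prop-1-en-2-yl)spiro[4.5]deca-6,9-dien-8-one
Conditions: Et3N, DMAP (cat.), CH2Cl2, 0 °C; used at once after filtration
Reagents that add atoms: none
Why: Amine-mediated O-silylation with a small dimethylchlorosilane should proceed readily at the hindered secondary alcohol and installs the radical precursor on the oxygen that will steer the next step.

Step 10
Reactants: 16 (2R,4S)-4-{[(bromomethyl)dimethylsilyl]oxy}-2-(prop-1-en-2-yl)spiro[4.5]deca-6,9-dien-8-one
Product: 19 tricyclic siloxane enone (spiro[4.5]dec-6-en-8-one bridged from O4 through SiMe2–CH2 to C10), via silylmethyl radical 17 (not isolated), via ring-closed keto radical 18 (not isolated)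
Conditions: Bu3SnH (1.3 equiv) and AIBN (0.2 equiv) added by syringe pump over 6 h, benzene (0.01 M), 80 °C
Reagents that add atoms: none
Why: Tributyltin radical abstracts bromine from 16 to give the nucleophilic α-silyl radical 17, which adds to the electron-poor β-carbon C10 of one enone arm, and the α-keto radical 18 at C9 then takes hydrogen from the stannane to carry the chain. The closest known reaction type is the radical cyclisation of (bromomethyl)dimethylsilyl ethers of allylic and homoallylic alcohols onto alkenes (silicon-tethered radical cyclisation). The 1-oxa-2-silacyclohexane ring (CH2, Si, O, C4, C5, C10) closes 6-exo-trig, preferred over 7-endo attack at C9 both by ring size and by the polarity match between the radical and the enone β-carbon. C5 and C10 become stereogenic in the same event and both are controlled by the C4 stereocentre: the short O–Si–CH2 span reaches only the arm on the oxygen-bearing face of ring A and only the C4-side face of that arm, so the new CH2 is cis to C4. The step needs arm and face selection on a dienone with identical arms, which the tether geometry secures, and it needs ring closure to outrun hydrogen transfer to 17, which slow stannane addition at high dilution secures.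

Step 11
Reactants: 19 tricyclic siloxane enone
Product: 20 (2R,4S,5S,10S)-4-hydroxy-10-methyl-2-(prop-1-en-2-yl)spiro[4.5]dec-6-en-8-one
Conditions: Bu4NF (4 equiv), wet DMF, 70 °C
Reagents that add atoms: none
Why: Fluoride-promoted protodesilylation of an oxasilacycle (the reductive methylation sequence known for such radical cyclisation products) should open the Si–O bond and protonate the primary carbon off activated silicon, leaving the C10 methyl cis to C4 and the free C4 alcohol; C10 is β to the ketone and cannot epimerise.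

Step 12
Reactants: 20 (2R,4S,5S,10S)-4-hydroxy-10-methyl-2-(prop-1-en-2-yl)spiro[4.5]dec-6-en-8-one; 21 3-methylbut-2-enoic acid
Product: 23 (2R,4S,5S,10S)-10-methyl-8-oxo-2-(prop-1-en-2-yl)spiro[4.5]dec-6-en-4-yl 3-methylbut-2-enoate, via mixed anhydride 22 (not isolated)
Conditions: 21, 2,4,6-trichlorobenzoyl chloride, Et3N, toluene, rt; then 20, DMAP, toluene, 40 °C
Reagents that add atoms: none
Why: Yamaguchi esterification acylates the hindered neopentyl-type alcohol through anhydride 22 and DMAP under amine-base conditions that avoid both deconjugation of the senecioyl unit and alkoxide formation at C4.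

Step 13
Reactants: 23 (2R,4S,5S,10S)-10-methyl-8-oxo-2-(prop-1-en-2-yl)spiro[4.5]dec-6-en-4-yl 3-methylbut-2-enoate
Product: 25 (2R,4S,5S,10S)-6,10-dimethyl-8-oxo-2-(prop-1-en-2-yl)spiro[4.5]dec-6-en-4-yl 3-methylbut-2-enoate, via silyl enol ether 24 (not isolated)
Conditions: Me2CuLi (from MeLi and CuBr·SMe2), TMSCl, THF, −78 °C; Et3N, pentane, filtration; then Pd(OAc)2 (1.2 equiv), MeCN, rt
Reagents that add atoms: lithium dimethylcuprate, [Li+].C[Cu-]C
Why: Gilman cuprate 1,4-addition trapped by TMSCl gives the regiodefined C7=C8 silyl enol ether 24, and Saegusa–Ito oxidation with Pd(OAc)2 restores the C6=C7 enone now carrying the C6 methyl; the transient C6 configuration is lost again, and the β,β-disubstituted senecioate should be inert to the cuprate at −78 °C.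

Step 14
Reactants: 25 (2R,4S,5S,10S)-6,10-dimethyl-8-oxo-2-(prop-1-en-2-yl)spiro[4.5]dec-6-en-4-yl 3-methylbut-2-enoate
Product: 26 (2R,4S,5S,9S,10R)-9-acetoxy-6,10-dimethyl-8-oxo-2-(prop-1-en-2-yl)spiro[4.5]dec-6-en-4-yl 3-methylbut-2-enoate
Conditions: Mn(OAc)3·2H2O (4 equiv), benzene, reflux (Dean–Stark)
Reagents that add atoms: manganese triacetate, CC(=O)[O-].CC(=O)[O-].CC(=O)[O-].[Mn+3]
Why: Mn(OAc)3 α'-acetoxylation of an enone is selective for the α' carbon C9 over the γ-methyl, and acetate should enter from the ring-B face opposite the adjacent C10 methyl and the C4 ester, giving the 9,10-trans acetate, which is also expected to be the more stable epimer at this epimerisable centre.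

**Compound list**

1 | 4-bromophenol | Oc1ccc(Br)cc1 | starting material
2 | tert-butyl(4-bromophenoxy)dimethylsilane | CC(C)(C)[Si](C)(C)Oc1ccc(Br)cc1 | intermediate
3 | furan-2(5H)-one | O=C1C=CCO1 | starting material
4 | potassium trifluoro(prop-1-en-2-yl)borate | C=C(C)[B-](F)(F)F.[K+] | starting material
5 | (R)-4-(prop-1-en-2-yl)dihydrofuran-2(3H)-one | C=C(C)[C@H]1CC(=O)OC1 | intermediate
6 | [4-(tert-butyldimethylsilyloxy)phenyl]lithium | [Li]c1ccc(O[Si](C)(C)C(C)(C)C)cc1 | intermediate
7 | lithium (4R)-2-[4-(tert-butyldimethylsilyloxy)phenyl]-4-(prop-1-en-2-yl)tetrahydrofuran-2-olate (hemiketal carbon unassigned) | C=C(C)[C@H]1CC([O-])(c2ccc(O[Si](C)(C)C(C)(C)C)cc2)OC1.[Li+] | intermediate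
8 | (3R)-1-[4-(tert-butyldimethylsilyloxy)phenyl]-3-(hydroxymethyl)-4-methylpent-4-en-1-one | C=C(C)[C@H](CO)CC(=O)c1ccc(O[Si](C)(C)C(C)(C)C)cc1 | intermediate
9 | (3R)-3-(bromomethyl)-1-[4-(tert-butyldimethylsilyloxy)phenyl]-4-methylpent-4-en-1-one | C=C(C)[C@H](CBr)CC(=O)c1ccc(O[Si](C)(C)C(C)(C)C)cc1 | intermediate
10 | (1S,3R)-3-(bromomethyl)-1-[4-(tert-butyldimethylsilyloxy)phenyl]-4-methylpent-4-en-1-ol | C=C(C)[C@H](CBr)C[C@H](O)c1ccc(O[Si](C)(C)C(C)(C)C)cc1 | intermediate
11 | tert-butyl{[(1S,3R)-3-(bromomethyl)-1-[4-(tert-butyldimethylsilyloxy)phenyl]-4-methylpent-4-en-1-yl]oxy}dimethylsilane | C=C(C)[C@H](CBr)C[C@H](O[Si](C)(C)C(C)(C)C)c1ccc(O[Si](C)(C)C(C)(C)C)cc1 | intermediate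
12 | tetrabutylammonium 4-[(1S,3R)-3-(bromomethyl)-1-(tert-butyldimethylsilyloxy)-4-methylpent-4-en-1-yl]phenolate | C=C(C)[C@H](CBr)C[C@H](O[Si](C)(C)C(C)(C)C)c1ccc([O-])cc1.CCCC[N+](CCCC)(CCCC)CCCC | intermediate
13 | (2R,4S)-4-(tert-butyldimethylsilyloxy)-2-(prop-1-en-2-yl)spiro[4.5]deca-6,9-dien-8-one (C4–O trans to the C2 isopropenyl) | C=C(C)[C@H]1C[C@H](O[Si](C)(C)C(C)(C)C)C2(C1)C=CC(=O)C=C2 | intermediate
14 | (2R,4S)-4-hydroxy-2-(prop-1-en-2-yl)spiro[4.5]deca-6,9-dien-8-one | C=C(C)[C@H]1C[C@H](O)C2(C1)C=CC(=O)C=C2 | intermediate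
15 | (bromomethyl)chlorodimethylsilane | C[Si](C)(Cl)CBr | starting material
16 | (2R,4S)-4-{[(bromomethyl)dimethylsilyl]oxy}-2-(prop-1-en-2-yl)spiro[4.5]deca-6,9-dien-8-one | C=C(C)[C@H]1C[C@H](O[Si](C)(C)CBr)C2(C1)C=CC(=O)C=C2 | intermediate
17 | silylmethyl radical derived from 16 | C=C(C)[C@H]1C[C@H](O[Si](C)(C)[CH2])C2(C1)C=CC(=O)C=C2 | intermediate
18 | ring-closed C9 α-keto radical | C=C(C)[C@H]1C[C@@H]2O[Si](C)(C)C[C@H]3[CH]C(=O)C=C[C@@]23C1 | intermediate
19 | tricyclic siloxane enone: spiro[4.5]dec-6-en-8-one with O4–SiMe2–CH2–C10 bridge, bridge CH2 cis to C4 on ring B, C10 on the oxygen-bearing face of ring A | C=C(C)[C@H]1C[C@@H]2O[Si](C)(C)C[C@H]3CC(=O)C=C[C@@]23C1 | intermediate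
20 | (2R,4S,5S,10S)-4-hydroxy-10-methyl-2-(prop-1-en-2-yl)spiro[4.5]dec-6-en-8-one | C=C(C)[C@H]1C[C@H](O)[C@]2(C1)C=CC(=O)C[C@@H]2C | intermediate
21 | 3-methylbut-2-enoic acid | CC(C)=CC(=O)O | starting material
22 | 3-methylbut-2-enoic 2,4,6-trichlorobenzoic anhydride | CC(C)=CC(=O)OC(=O)c1c(Cl)cc(Cl)cc1Cl | intermediate
23 | (2R,4S,5S,10S)-10-methyl-8-oxo-2-(prop-1-en-2-yl)spiro[4.5]dec-6-en-4-yl 3-methylbut-2-enoate | C=C(C)[C@H]1C[C@H](OC(=O)C=C(C)C)[C@]2(C1)C=CC(=O)C[C@@H]2C | intermediate
24 | 6,10-dimethyl-2-(prop-1-en-2-yl)-8-(trimethylsilyloxy)spiro[4.5]dec-7-en-4-yl 3-methylbut-2-enoate (C2, C4, C5, C10 as in 23; C6 either configuration) | C=C(C)[C@H]1C[C@H](OC(=O)C=C(C)C)[C@]2(C1)C(C)C=C(O[Si](C)(C)C)C[C@@H]2C | intermediate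
25 | (2R,4S,5S,10S)-6,10-dimethyl-8-oxo-2-(prop-1-en-2-yl)spiro[4.5]dec-6-en-4-yl 3-methylbut-2-enoate | C=C(C)[C@H]1C[C@H](OC(=O)C=C(C)C)[C@]2(C1)C(C)=CC(=O)C[C@@H]2C | intermediate
26 | (2R,4S,5S,9S,10R)-9-acetoxy-6,10-dimethyl-8-oxo-2-(prop-1-en-2-yl)spiro[4.5]dec-6-en-4-yl 3-methylbut-2-enoate (CNP0218315.1) | C=C(C)[C@H]1C[C@H](OC(=O)C=C(C)C)[C@]2(C1)C(C)=CC(=O)[C@@H](OC(C)=O)[C@@H]2C | target

**Step count and risks**

Total step count: 14. Longest linear sequence: 13 steps (steps 2 to 14, from furan-2(5H)-one 3); step 1 is a one-step side branch.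

Step 11 is the most exposed. Once fluoride releases the C4 alkoxide next to the enone, vinylogous retro-aldol cleavage of the C4–C5 bond may compete, and the enone may self-condense under hot basic fluoride before the slow carbon–silicon protonolysis is complete. The fallback takes C8 out of the ketone oxidation level for the desilylation. It sets out from 19: 1,2-reduction under Luche conditions (NaBH4, CeCl3·7H2O, MeOH, −40 °C) should give the C8 allylic alcohol of the siloxane F1 as an inconsequential epimer mixture. The same Bu4NF/DMF treatment, now without an electron sink beside C5, should give the C4,C8-diol with the C10 methyl F2. MnO2 in CH2Cl2 should then oxidise only the allylic alcohol and return to the route at 20.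

Step 10 may suffer from hydrogen transfer to radical 17 before ring closure, or from slow addition at C10, which is flanked by the quaternary spiro carbon. The fallback keeps the C4 oxygen as the delivering group but replaces the covalent radical tether by alkoxide-directed ionic conjugate addition. It sets out from 14: excess MeMgBr in THF at −78 to 0 °C first forms the bromomagnesium alkoxide of 14 F3. Methylmagnesium bound at that alkoxide should then transfer methyl through a six-membered transition state to C10 of the syn arm from the C4 side. Aqueous NH4Cl work-up would give 20 directly, bypassing 16 and 19.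

Step 2 may fail through slow turnover with the poorly reactive butenolide, protodeboronation of the alkenyl reagent, or insufficient enantioselectivity. The fallback sets C2 by auxiliary-controlled deconjugative alkylation and sets out from 21. Oxalyl chloride with catalytic DMF gives 3-methylbut-2-enoyl chloride F4, which acylates lithiated (R)-4-benzyloxazolidin-2-one to give (R)-4-benzyl-3-(3-methylbut-2-enoyl)oxazolidin-2-one F5. Deprotonation with NaN(SiMe3)2 (THF, −78 °C) gives the extended enolate, and Evans alkylation with tert-butyl bromoacetate at the α-carbon, anti to the benzyl group, should give tert-butyl (3R)-3-{[(4R)-4-benzyl-2-oxooxazolidin-3-yl]carbonyl}-4-methylpent-4-enoate F6. LiBH4 (Et2O, one equivalent of water, 0 °C) removes the auxiliary reductively to give tert-butyl (3R)-3-(hydroxymethyl)-4-methylpent-4-enoate F7. Acid-catalysed lactonisation (PPTS, toluene, 80 °C) then returns to the route at 5.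

Further compounds
F1 | step 11 | C8 allylic alcohol of siloxane 19 (both C8 epimers) | C=C(C)[C@H]1C[C@@H]2O[Si](C)(C)C[C@H]3CC(O)C=C[C@@]23C1
F2 | step 11 | 10-methyl-2-(prop-1-en-2-yl)spiro[4.5]dec-6-ene-4,8-diol (C2, C4, C5, C10 as in 20; both C8 epimers) | C=C(C)[C@H]1C[C@H](O)[C@]2(C1)C=CC(O)C[C@@H]2C
F3 | step 10 | bromomagnesium alkoxide of 14 | C=C(C)[C@H]1C[C@H](O[Mg]Br)C2(C1)C=CC(=O)C=C2
F4 | step 2 | 3-methylbut-2-enoyl chloride | CC(C)=CC(=O)Cl
F5 | step 2 | (R)-4-benzyl-3-(3-methylbut-2-enoyl)oxazolidin-2-one | CC(C)=CC(=O)N1[C@H](Cc2ccccc2)COC1=O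
F6 | step 2 | tert-butyl (3R)-3-{[(4R)-4-benzyl-2-oxooxazolidin-3-yl]carbonyl}-4-methylpent-4-enoate | C=C(C)[C@H](C(=O)N1[C@H](Cc2ccccc2)COC1=O)CC(=O)OC(C)(C)C
F7 | step 2 | tert-butyl (3R)-3-(hydroxymethyl)-4-methylpent-4-enoate | C=C(C)[C@H](CO)CC(=O)OC(C)(C)C
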